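I begin from a leftover. In this flask Q is charged at 92 mM against 80 mM of G, and my working guess is that each G takes up one Q. A surplus of Q over G, 12.0 mM, then stays over and no G stays free. X turns J into D and E into L, and I suspect G of carrying the exchange between J and E.

the same everywhere: J 0.80 M; E 0.80 M; G 80 mM; Q 92 mM

| run | X | remark | time |
|---|---|---|---|
| green | 1.6 M | the very flask that is asked about, followed so far |  |
| flask | 1.60 M |  | 6.0 min |

- green (time / s: D / %, L / %, J / %): 10.0: 21, 13, 32; 12.0: 24, 13, 24; 20.0: 32, 18, 18; 30.0: 36, 23, 15; 50.0: 41, 30, 9; 80.0: 43, 37, 4

(scatter of a reading: 1.5 percentage points)

- D and L together, in percent of the J and E charged together, at 6.0 min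
- excess of D over L in the product at 6.0 min
- whether the exchange between J and E keeps pace with the reaction: how far the product's excess at 6.0 min gets from its value without exchange to its value with instant exchange (above 80% keeps pace, below 20% hardly takes part, else lags behind)

- X is single-handed; J and E are mirror images of each other, charged as a racemate, each of them at the stated concentration
- an excess is the difference of the two amounts in percent of their sum
- an excess is below zero if the other one leads
- the handed part of X does not stay in what it makes, so the products of the two hands are mirror images too

Does the green run, which is this same flask, allow that guess? At 80.0 s E stands at 16.0% against J at 4%, so a working exchange would lift J and D together above their charged 50.0%. They read 47.0%, with each reading scattering by 1.5 percentage points, so I take the exchange as absent.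

How much is at stake in that? At 50.0 s the logarithm of charged over remaining, J against E, gives a selectivity factor of 1.87, as a reading. Product forming while J and E stand equal would therefore carry an excess near 30.3%, which is a ratio of formation at that moment and not the flask's excess at 6.0 min. At 80.0 s in the green run the readings put D ahead of L by 6 points and E ahead of J by 12 points, so I do not equate the two leads. My answer on the pace is that the exchange hardly takes part.

The forecast gives 94%, an excess of 5% and hardly takes part, on the ground that “Each hand keeps to itself”.

    G + Q → Z (k = 11.8 /M/s)
    J + G ⇌ E + G, rate k2*[G]*[J] forward; the back reaction follows from the equilibrium constant (k = 0.102 /M/s)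
    D ⇌ L (k = 0.00171 /s)
    X + E → L (k = 0.0207 /M/s)
    X + J → D (k = 0.0418 /M/s)

The flask gives 93.4%, an excess of −0.106% and hardly takes part, with 0.66% of the way covered. The point of parting is the excess: the scheme holds D ⇌ L at 0.00171 /s, and at 6.00 min D and L stand at 46.7% and 46.8%. In this flask G is at 0% and Q at 13.0% of its charge, the surplus being 13.0% of it. With Q at 0.023 M the surplus turns round: G exceeds Q by 57.0 mM, which is 71.2% of G, and that neighbour keeps G at 71.2% with an excess of 5.67%.

(The runs are simulated with made-up constants, and the scatter is random.)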